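**Plan**
- Retrosynthetic cuts: the acetate goes back to a C18 nitrile; the chain is cut at C12–C13 (B-alkyl Suzuki coupling with chloroprene) and C11=C12 (Wittig); the 8-OH/C17 methyl goes back to an 8(17)-methylene and the 5-H/6-OH pair to a C5=C6 alkene; ring B is cut at C9–C10 and C7–C8 (Diels–Alder); the diene is cut at C5–C6 (vinylation) and C4–CH3 (asymmetric methylation).
- Enabling feature: in ring B the 6-OH is cis to H5 at the ring fusion, C8 carries OH and CH3, and C9 carries a one-carbon branch. This is the footprint of a ring B cyclohexene with C5=C6, an 8(17)-methylene and a C9 ester, which is what a ring A diene C10=C5–C6=C7 gives on adding to the conjugated C=C of an allenoate.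
- Forward order: ring A is bought as ethyl 2-oxocyclohexanecarboxylate and turned into the chiral vinylcyclohexene nitrile (steps 1–8); ring B closes in step 9; the C8 and C6 oxygens follow (steps 11, 12); the chain is joined at C11 (steps 14–17); C18 is finished last (steps 18–21).
- Stereochemistry: C4 from a valine-enamine methylation; C10 from diene-face selection steered by the slim C4 nitrile; C9 from dienolate protonation; C8, C5 and C6 from reagent approach anti to the axial C20 and C19 methyl groups.

Key step: step 9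

Assumption: the ether-ligated lithio enamine of step 2 is taken to be methylated on the lithium-bound face anti to the valine isopropyl group, which gives the (S)-keto ester from tert-butyl L-valinate; if the sense proves opposite, tert-butyl D-valinate under the same conditions supplies the same (S)-series and nothing downstream changes.

Remark on names: bicyclic intermediates carry labdane locants (C11 on C9, C17 on C8, C18 and C19 on C4, C20 on C10) and are named as 12,13,14,15,16-pentanorlabdanes; "18-nitrilo" means that C18 is the nitrile carbon.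

**Route**

Step 1
Reactants: 1 ethyl 2-oxocyclohexane-1-carboxylate; 2 tert-butyl L-valinate
Product: 3 tert-butyl (2S)-2-{[2-(ethoxycarbonyl)cyclohex-1-en-1-yl]amino}-3-methylbutanoate
Conditions: BF3·OEt2 (cat.), toluene, reflux, Dean–Stark trap
Reagents that add atoms: none
Why: Acid-catalysed condensation of a β-keto ester with a primary amine should give the hydrogen-bonded (Z)-enamino ester, driven by removal of water and leaving the valine stereocentre untouched.

Step 2
Reactants: 3 tert-butyl (2S)-2-{[2-(ethoxycarbonyl)cyclohex-1-en-1-yl]amino}-3-methylbutanoate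
Product: 6 ethyl (1S)-1-methyl-2-oxocyclohexane-1-carboxylate, via lithio enamine 4 (not isolated), via methylated ketimine 5 (not isolated)
Conditions: LiN(iPr)2 (1.2 equiv), toluene, −78 °C; THF (2 equiv), then MeI, −78 → −40 °C; 10% aq. citric acid, rt
Reagents that add atoms: iodomethane, CI; water, O
Why: Koga-type asymmetric alkylation of a chiral lithio enamine, in which lithium is chelated by the nitrogen and both ester carbonyls and iodomethane is delivered anti to the isopropyl group to set the quaternary C4 as (S), after which mild acid hydrolysis of the ketimine releases the keto ester and the auxiliary.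

Step 3
Reactants: 6 ethyl (1S)-1-methyl-2-oxocyclohexane-1-carboxylate
Product: 8 ethyl (1S,3RS)-1,3-dimethyl-2-oxocyclohexane-1-carboxylate, via lithium enolate 7 (not isolated)
Conditions: LiN(iPr)2, THF, −78 °C; MeI, −78 → 0 °C
Reagents that add atoms: iodomethane, CI
Why: The quaternary α-carbon leaves C3 as the only enolisable position, so kinetic enolate methylation can only install the future C20 methyl, and the C3 epimer ratio is irrelevant because this carbon becomes sp2 in step 4.

Step 4
Reactants: 8 ethyl (1S,3RS)-1,3-dimethyl-2-oxocyclohexane-1-carboxylate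
Product: 10 ethyl (1S)-1,3-dimethyl-2-[(trifluoromethanesulfonyl)oxy]cyclohex-2-ene-1-carboxylate, via tetrasubstituted lithium enolate 9 (not isolated)
Conditions: LiN(iPr)2, THF, −78 → 0 °C; PhNTf2, 0 °C → rt
Reagents that add atoms: N-phenylbis(trifluoromethanesulfonimide), O=S(=O)(N(c1ccccc1)S(=O)(=O)C(F)(F)F)C(F)(F)F
Why: Only the C3 methine can be deprotonated, so the tetrasubstituted enolate forms regiospecifically and is O-sulfonylated (enol triflate formation, precedented for 2,2,6-trisubstituted cyclohexanones).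

Step 5
Reactants: 10 ethyl (1S)-1,3-dimethyl-2-[(trifluoromethanesulfonyl)oxy]cyclohex-2-ene-1-carboxylate; 11 potassium vinyltrifluoroborate
Product: 12 ethyl (1S)-2-ethenyl-1,3-dimethylcyclohex-2-ene-1-carboxylate
Conditions: PdCl2(dppf)·CH2Cl2 (5 mol %), Cs2CO3, THF/H2O (10:1), 70 °C
Reagents that add atoms: none
Why: Suzuki–Miyaura coupling of an alkenyl triflate with a vinyltrifluoroborate, with a bidentate ferrocenylphosphine catalyst that should tolerate the doubly flanked triflate and deliver the 1-vinylcyclohexene diene without touching C4.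

Step 6
Reactants: 12 ethyl (1S)-2-ethenyl-1,3-dimethylcyclohex-2-ene-1-carboxylate
Product: 13 (1S)-2-ethenyl-1,3-dimethylcyclohex-2-ene-1-carboxylic acid
Conditions: KOtBu (6 equiv), H2O (2 equiv), THF, rt → 40 °C; then cold 1 M HCl to pH 3
Reagents that add atoms: water, O
Why: "Anhydrous hydroxide" saponification (Gassman conditions) is the standard answer to esters on quaternary carbons and runs at a temperature at which the diene should neither isomerise nor undergo a 1,5-hydrogen shift.

Step 7
Reactants: 13 (1S)-2-ethenyl-1,3-dimethylcyclohex-2-ene-1-carboxylic acid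
Product: 15 (1S)-2-ethenyl-1,3-dimethylcyclohex-2-ene-1-carboxamide, via acid chloride 14 (not isolated)
Conditions: 1-chloro-N,N,2-trimethylprop-1-en-1-amine, CH2Cl2, 0 °C → rt; then NH3 (0.5 M in 1,4-dioxane), 0 °C
Reagents that add atoms: ammonia, N
Why: Neutral acid chloride formation with the chloroenamine (Ghosez reagent) keeps HCl away from the acid-sensitive diene, and ammonolysis of the acyl chloride gives the primary amide.

Step 8
Reactants: 15 (1S)-2-ethenyl-1,3-dimethylcyclohex-2-ene-1-carboxamide
Product: 16 (1S)-2-ethenyl-1,3-dimethylcyclohex-2-ene-1-carbonitrile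
Conditions: (CF3CO)2O, pyridine, CH2Cl2, 0 °C
Reagents that add atoms: none
Why: Dehydration of a primary carboxamide to the nitrile through its O-trifluoroacetyl imidate, at a quaternary centre that cannot epimerise.

Step 9
Reactants: 16 (1S)-2-ethenyl-1,3-dimethylcyclohex-2-ene-1-carbonitrile; 17 ethyl buta-2,3-dienoate
Product: 18 ethyl (4S,10S)-18-nitrilo-12,13,14,15,16-pentanorlabda-5,8(17)-dien-11-oate (pair of C9 epimers; the exo adduct is identical with 20)
Conditions: 17 (4 equiv), 2,6-di-tert-butyl-4-methylphenol (cat.), degassed toluene (2 M), 105 °C, sealed tube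
Reagents that add atoms: none
Why: A concerted but asynchronous thermal [4+2] cycloaddition (Diels–Alder reaction) joins the C10=C5–C6=C7 diene to the ester-conjugated C=C of the allenoate, the C7–C8 bond to the electrophilic central allene carbon running ahead of the C9–C10 bond at the tetrasubstituted terminus, so the ester ends on C9 and the untouched allene C=C becomes the 8(17)-methylene. The closest known reaction type is the thermal cycloaddition of 1-vinyl-2,6,6-trimethylcyclohexene with acetylenic esters, combined with the use of allenoates as slim, reactive dienophiles. Ring B closes as the six-membered cycloadduct ring in one intermolecular suprafacial event that forms two sigma bonds and leaves C5=C6 behind. C10 is set by the diene face: in the reactive s-cis conformer the C4 methyl should sit pseudoaxial and the linear nitrile pseudoequatorial to minimise A(1,2) strain with the in-plane vinyl group, so the dienophile adds anti to that methyl, on the nitrile face, which places C20 cis to C19. C9 is set only by the endo/exo mode, which is not expected to be selective, and is therefore corrected in step 10. The step needs regioselectivity (unsubstituted C7 to the allene β-carbon, secured by the dialkyl-substituted C10 terminus and by sterics) and C10 face selectivity (secured by the small nitrile at C4).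

Step 10
Reactants: 18 ethyl (4S,10S)-18-nitrilo-12,13,14,15,16-pentanorlabda-5,8(17)-dien-11-oate (pair of C9 epimers)
Product: 20 ethyl (4S,9R,10S)-18-nitrilo-12,13,14,15,16-pentanorlabda-5,8(17)-dien-11-oate, via lithium dienolate 19 (not isolated)
Conditions: LiN(iPr)2 (1.5 equiv), THF, −78 → −40 °C; AcOH in THF, −78 °C
Reagents that add atoms: none
Why: Both epimers give the same extended ester dienolate, and kinetic protonation at the α-carbon anti to the pseudoaxial C20 methyl (deconjugative dienolate protonation) should keep the 8(17)-alkene and put the ester cis to C20, which is also the more stable equatorial epimer.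

Step 11
Reactants: 20 ethyl (4S,9R,10S)-18-nitrilo-12,13,14,15,16-pentanorlabda-5,8(17)-dien-11-oate
Product: 21 ethyl (4S,8S,9S,10S)-8-hydroxy-18-nitrilo-12,13,14,15,16-pentanorlabd-5-en-11-oate
Conditions: Co(acac)2 (20 mol %), PhSiH3 (2.5 equiv), O2 (1 atm), THF, 0 °C → rt
Reagents that add atoms: dioxygen, O=O
Why: Mukaiyama hydration, in which hydrogen-atom transfer from a cobalt hydride to C17 gives the tertiary C8 radical and O2 traps it anti to the syn-axial C20 methyl to give the 8-ol trans to C20, while the 1,1-disubstituted alkene should react far faster than the C5=C6 alkene buried between two quaternary carbons.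

Step 12
Reactants: 21 ethyl (4S,8S,9S,10S)-8-hydroxy-18-nitrilo-12,13,14,15,16-pentanorlabd-5-en-11-oate
Product: 23 ethyl (4S,5S,6R,8S,9S,10R)-6,8-dihydroxy-18-nitrilo-12,13,14,15,16-pentanorlabdan-11-oate, via C6 alkylborane 22 (not isolated)
Conditions: BH3·THF (4 equiv), THF, 0 °C → rt; then 30% aq. H2O2, 3 M aq. NaOAc, 0 °C → rt
Reagents that add atoms: hydrogen peroxide, OO
Why: Brown hydroboration–oxidation adds H–B syn across C5=C6 from the face opposite the C19 and C20 methyl groups (boron on C6, hydrogen on C5), so oxidation with retention should give the trans-decalin with 6-OH cis to H5, and BH3 at 0–25 °C reacts with the alkene well before the ester or the tertiary nitrile.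

Step 13
Reactants: 23 ethyl (4S,5S,6R,8S,9S,10R)-6,8-dihydroxy-18-nitrilo-12,13,14,15,16-pentanorlabdan-11-oate
Product: 24 ethyl (4S,5S,6R,8S,9S,10R)-18-nitrilo-6,8-bis(triethylsilyloxy)-12,13,14,15,16-pentanorlabdan-11-oate
Conditions: Et3SiOTf (3 equiv), 2,6-lutidine (5 equiv), CH2Cl2, −40 °C → rt
Reagents that add atoms: triethylsilyl trifluoromethanesulfonate, CC[Si](CC)(CC)OS(=O)(=O)C(F)(F)F
Why: Silyl triflate with lutidine is strong enough for the tertiary 8-OH as well as the secondary 6-OH, and capping the 6-OH also prevents its addition to the neighbouring (peri) nitrile in the later basic steps.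

Step 14
Reactants: 24 ethyl (4S,5S,6R,8S,9S,10R)-18-nitrilo-6,8-bis(triethylsilyloxy)-12,13,14,15,16-pentanorlabdan-11-oate
Product: 25 (4S,5S,6R,8S,9R,10R)-11-hydroxy-6,8-bis(triethylsilyloxy)-12,13,14,15,16-pentanorlabdane-18-nitrile
Conditions: LiBH4 (4 equiv), MeOH (2 equiv), THF, 0 → 55 °C
Reagents that add atoms: none
Why: Methanol-activated LiBH4 reduces esters but not nitriles or silyl ethers (chemoselective ester reduction), which differentiates C11 from C18.

Step 15
Reactants: 25 (4S,5S,6R,8S,9R,10R)-11-hydroxy-6,8-bis(triethylsilyloxy)-12,13,14,15,16-pentanorlabdane-18-nitrile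
Product: 26 (4S,5S,6R,8S,9S,10R)-11-oxo-6,8-bis(triethylsilyloxy)-12,13,14,15,16-pentanorlabdane-18-nitrile
Conditions: Dess–Martin periodinane, pyridine, CH2Cl2, 0 °C → rt
Reagents that add atoms: none
Why: Dess–Martin oxidation of the primary alcohol under buffered conditions, giving an aldehyde that is already the more stable equatorial C9 epimer.

Step 16
Reactants: 26 (4S,5S,6R,8S,9S,10R)-11-oxo-6,8-bis(triethylsilyloxy)-12,13,14,15,16-pentanorlabdane-18-nitrile
Product: 27 (4S,5S,6R,8S,9S,10R)-6,8-bis(triethylsilyloxy)-13,14,15,16-tetranorlabd-11-ene-18-nitrile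
Conditions: Ph3PCH3Br, KN(SiMe3)2, THF, 0 °C; then 26, −78 → 0 °C
Reagents that add atoms: methyltriphenylphosphonium bromide, C[P+](c1ccccc1)(c1ccccc1)c1ccccc1.[Br-]
Why: Wittig methylenation with the small non-stabilised ylide should cope with the flanked aldehyde, and because the β-oxygen is silylated no retro-aldol alkoxide can form.

Step 17
Reactants: 27 (4S,5S,6R,8S,9S,10R)-6,8-bis(triethylsilyloxy)-13,14,15,16-tetranorlabd-11-ene-18-nitrile; 28 chloroprene (2-chlorobuta-1,3-diene, stabilised solution)
Product: 30 (4S,5S,6R,8S,9S,10R)-6,8-bis(triethylsilyloxy)labda-13(16),14-diene-18-nitrile, via B-alkyl-9-BBN adduct 29 (not isolated)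
Conditions: 9-BBN dimer, THF, 0 °C → rt; then 28 (3 equiv), Pd(OAc)2 (5 mol %), SPhos (2-dicyclohexylphosphino-2',6'-dimethoxybiphenyl, 10 mol %), 3 M aq. K3PO4, 2,6-di-tert-butyl-4-methylphenol (cat.), THF, 45 °C
Reagents that add atoms: none
Why: 9-BBN adds anti-Markovnikov to the only monosubstituted alkene, and the B-alkyl borane should undergo B-alkyl Suzuki–Miyaura coupling with the alkenyl chloride under a dialkylbiarylphosphine–palladium catalyst to install the 2-substituted buta-1,3-diene, the nitrile and silyl ethers being inert.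

Step 18
Reactants: 30 (4S,5S,6R,8S,9S,10R)-6,8-bis(triethylsilyloxy)labda-13(16),14-diene-18-nitrile
Product: 32 (4S,5S,6R,8S,9S,10R)-6,8-bis(triethylsilyloxy)labda-13(16),14-dien-18-al, via N-aluminio aldimine 31 (not isolated)
Conditions: iBu2AlH (2.5 equiv), toluene, −78 → 0 °C; aq. KNaC4H4O6 (potassium sodium tartrate), then pH 4 citrate buffer, rt
Reagents that add atoms: water, O
Why: iBu2AlH adds once to a nitrile and stops at the N-aluminio aldimine, whose hydrolysis gives the neopentyl aldehyde (nitrile-to-aldehyde reduction), leaving the 1,3-diene and silyl ethers untouched at low temperature.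

Step 19
Reactants: 32 (4S,5S,6R,8S,9S,10R)-6,8-bis(triethylsilyloxy)labda-13(16),14-dien-18-al
Product: 33 (4S,5S,6R,8S,9S,10R)-6,8-bis(triethylsilyloxy)labda-13(16),14-dien-18-ol
Conditions: NaBH4, MeOH/THF, −20 → 0 °C
Reagents that add atoms: none
Why: Borohydride reduction of an aldehyde on a quaternary carbon, where nothing can epimerise, kept cold and short so that the 6-O-silyl group stays in place.

Step 20
Reactants: 33 (4S,5S,6R,8S,9S,10R)-6,8-bis(triethylsilyloxy)labda-13(16),14-dien-18-ol
Product: 34 (4S,5S,6R,8S,9S,10R)-6,8-bis(triethylsilyloxy)labda-13(16),14-dien-18-yl acetate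
Conditions: Ac2O, pyridine, DMAP (cat.), CH2Cl2, rt
Reagents that add atoms: acetic anhydride, CC(=O)OC(C)=O
Why: DMAP-catalysed acetylation of the only free hydroxyl group, so no selectivity among the three oxygens is needed.

Step 21
Reactants: 34 (4S,5S,6R,8S,9S,10R)-6,8-bis(triethylsilyloxy)labda-13(16),14-dien-18-yl acetate
Product: 35 (4S,5S,6R,8S,9S,10R)-6,8-dihydroxylabda-13(16),14-dien-18-yl acetate (CNP0317825.1)
Conditions: HF·pyridine, pyridine, THF, 0 °C → rt
Reagents that add atoms: none
Why: Pyridine-buffered HF·pyridine should cleave the secondary and tertiary triethylsilyl ethers (fluoride desilylation) without acyl migration, acetate hydrolysis or protonation of the diene.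

**Compound list**

1 | ethyl 2-oxocyclohexane-1-carboxylate | CCOC(=O)C1CCCCC1=O | starting material
2 | tert-butyl L-valinate, tert-butyl (2S)-2-amino-3-methylbutanoate | CC(C)[C@H](N)C(=O)OC(C)(C)C | starting material
3 | tert-butyl (2S)-2-{[2-(ethoxycarbonyl)cyclohex-1-en-1-yl]amino}-3-methylbutanoate | CCOC(=O)C1=C(N[C@@H](C(C)C)C(=O)OC(C)(C)C)CCCC1 | intermediate
4 | N-lithio derivative of 3 (lithio enamine) | CCOC(=O)C1=C(N([Li])[C@@H](C(C)C)C(=O)OC(C)(C)C)CCCC1 | intermediate
5 | tert-butyl (2S)-2-{[(2S)-2-(ethoxycarbonyl)-2-methylcyclohexylidene]amino}-3-methylbutanoate | CCOC(=O)[C@@]1(C)CCCCC1=N[C@@H](C(C)C)C(=O)OC(C)(C)C | intermediate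
6 | ethyl (1S)-1-methyl-2-oxocyclohexane-1-carboxylate | CCOC(=O)[C@@]1(C)CCCCC1=O | intermediate
7 | lithium (6S)-6-(ethoxycarbonyl)-6-methylcyclohex-1-en-1-olate | CCOC(=O)[C@@]1(C)CCCC=C1O[Li] | intermediate
8 | ethyl (1S,3RS)-1,3-dimethyl-2-oxocyclohexane-1-carboxylate | CCOC(=O)[C@@]1(C)CCCC(C)C1=O | intermediate
9 | lithium (6S)-6-(ethoxycarbonyl)-2,6-dimethylcyclohex-1-en-1-olate | CCOC(=O)[C@@]1(C)CCCC(C)=C1O[Li] | intermediate
10 | ethyl (1S)-1,3-dimethyl-2-[(trifluoromethanesulfonyl)oxy]cyclohex-2-ene-1-carboxylate | CCOC(=O)[C@@]1(C)CCCC(C)=C1OS(=O)(=O)C(F)(F)F | intermediate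
11 | potassium vinyltrifluoroborate | C=C[B-](F)(F)F.[K+] | starting material
12 | ethyl (1S)-2-ethenyl-1,3-dimethylcyclohex-2-ene-1-carboxylate | CCOC(=O)[C@@]1(C)CCCC(C)=C1C=C | intermediate
13 | (1S)-2-ethenyl-1,3-dimethylcyclohex-2-ene-1-carboxylic acid | OC(=O)[C@@]1(C)CCCC(C)=C1C=C | intermediate
14 | (1S)-2-ethenyl-1,3-dimethylcyclohex-2-ene-1-carbonyl chloride | ClC(=O)[C@@]1(C)CCCC(C)=C1C=C | intermediate
15 | (1S)-2-ethenyl-1,3-dimethylcyclohex-2-ene-1-carboxamide | NC(=O)[C@@]1(C)CCCC(C)=C1C=C | intermediate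
16 | (1S)-2-ethenyl-1,3-dimethylcyclohex-2-ene-1-carbonitrile | N#C[C@@]1(C)CCCC(C)=C1C=C | intermediate
17 | ethyl buta-2,3-dienoate | C=C=CC(=O)OCC | starting material
18 | ethyl (4S,10S)-18-nitrilo-12,13,14,15,16-pentanorlabda-5,8(17)-dien-11-oate, pair of C9 epimers [ethyl (1RS,5S,8aS)-5-cyano-5,8a-dimethyl-2-methylidene-1,2,3,5,6,7,8,8a-octahydronaphthalene-1-carboxylate] | CCOC(=O)C1[C@]2(C)CCC[C@](C)(C#N)C2=CCC1=C | intermediate
19 | lithium dienolate of 18 (C9=C11 enolate conjugated with the 8(17)-alkene) | CCOC(O[Li])=C1[C@]2(C)CCC[C@](C)(C#N)C2=CCC1=C | intermediate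
20 | ethyl (4S,9R,10S)-18-nitrilo-12,13,14,15,16-pentanorlabda-5,8(17)-dien-11-oate (ester cis to C20) | CCOC(=O)[C@H]1[C@]2(C)CCC[C@](C)(C#N)C2=CCC1=C | intermediate
21 | ethyl (4S,8S,9S,10S)-8-hydroxy-18-nitrilo-12,13,14,15,16-pentanorlabd-5-en-11-oate (8-OH trans to C20) | CCOC(=O)[C@H]1[C@]2(C)CCC[C@](C)(C#N)C2=CC[C@]1(C)O | intermediate
22 | C6 alkylborane of 21 (6-boryl, 8-O-boryl; boron trans to C20) | CCOC(=O)[C@H]1[C@]2(C)CCC[C@](C)(C#N)[C@H]2[C@H]([BH2])C[C@]1(C)O[BH2] | intermediate
23 | ethyl (4S,5S,6R,8S,9S,10R)-6,8-dihydroxy-18-nitrilo-12,13,14,15,16-pentanorlabdan-11-oate | CCOC(=O)[C@H]1[C@]2(C)CCC[C@](C)(C#N)[C@H]2[C@H](O)C[C@]1(C)O | intermediate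
24 | ethyl (4S,5S,6R,8S,9S,10R)-18-nitrilo-6,8-bis(triethylsilyloxy)-12,13,14,15,16-pentanorlabdan-11-oate | CCOC(=O)[C@H]1[C@]2(C)CCC[C@](C)(C#N)[C@H]2[C@H](O[Si](CC)(CC)CC)C[C@]1(C)O[Si](CC)(CC)CC | intermediate
25 | (4S,5S,6R,8S,9R,10R)-11-hydroxy-6,8-bis(triethylsilyloxy)-12,13,14,15,16-pentanorlabdane-18-nitrile | OC[C@H]1[C@]2(C)CCC[C@](C)(C#N)[C@H]2[C@H](O[Si](CC)(CC)CC)C[C@]1(C)O[Si](CC)(CC)CC | intermediate
26 | (4S,5S,6R,8S,9S,10R)-11-oxo-6,8-bis(triethylsilyloxy)-12,13,14,15,16-pentanorlabdane-18-nitrile | O=C[C@H]1[C@]2(C)CCC[C@](C)(C#N)[C@H]2[C@H](O[Si](CC)(CC)CC)C[C@]1(C)O[Si](CC)(CC)CC | intermediate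
27 | (4S,5S,6R,8S,9S,10R)-6,8-bis(triethylsilyloxy)-13,14,15,16-tetranorlabd-11-ene-18-nitrile | C=C[C@H]1[C@]2(C)CCC[C@](C)(C#N)[C@H]2[C@H](O[Si](CC)(CC)CC)C[C@]1(C)O[Si](CC)(CC)CC | intermediate
28 | chloroprene, 2-chlorobuta-1,3-diene | C=CC(Cl)=C | starting material
29 | 12-(9-borabicyclo[3.3.1]nonan-9-yl) derivative of the saturated chain of 27 | C(C[C@H]1[C@]2(C)CCC[C@](C)(C#N)[C@H]2[C@H](O[Si](CC)(CC)CC)C[C@]1(C)O[Si](CC)(CC)CC)B1C2CCCC1CCC2 | intermediate
30 | (4S,5S,6R,8S,9S,10R)-6,8-bis(triethylsilyloxy)labda-13(16),14-diene-18-nitrile | C=CC(=C)CC[C@H]1[C@]2(C)CCC[C@](C)(C#N)[C@H]2[C@H](O[Si](CC)(CC)CC)C[C@]1(C)O[Si](CC)(CC)CC | intermediate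
31 | N-(diisobutylaluminio) aldimine of 32 | C=CC(=C)CC[C@H]1[C@]2(C)CCC[C@](C)(C=N[Al](CC(C)C)CC(C)C)[C@H]2[C@H](O[Si](CC)(CC)CC)C[C@]1(C)O[Si](CC)(CC)CC | intermediate
32 | (4S,5S,6R,8S,9S,10R)-6,8-bis(triethylsilyloxy)labda-13(16),14-dien-18-al | C=CC(=C)CC[C@H]1[C@]2(C)CCC[C@](C)(C=O)[C@H]2[C@H](O[Si](CC)(CC)CC)C[C@]1(C)O[Si](CC)(CC)CC | intermediate
33 | (4S,5S,6R,8S,9S,10R)-6,8-bis(triethylsilyloxy)labda-13(16),14-dien-18-ol | C=CC(=C)CC[C@H]1[C@]2(C)CCC[C@](C)(CO)[C@H]2[C@H](O[Si](CC)(CC)CC)C[C@]1(C)O[Si](CC)(CC)CC | intermediate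
34 | (4S,5S,6R,8S,9S,10R)-6,8-bis(triethylsilyloxy)labda-13(16),14-dien-18-yl acetate | C=CC(=C)CC[C@H]1[C@]2(C)CCC[C@](C)(COC(C)=O)[C@H]2[C@H](O[Si](CC)(CC)CC)C[C@]1(C)O[Si](CC)(CC)CC | intermediate
35 | (4S,5S,6R,8S,9S,10R)-6,8-dihydroxylabda-13(16),14-dien-18-yl acetate | C=CC(=C)CC[C@H]1[C@]2(C)CCC[C@](C)(COC(C)=O)[C@H]2[C@H](O)C[C@]1(C)O | target

**Step count**

Total step count: 21. Longest linear sequence: 21 steps (the route is linear from 1).

**Steps most likely to fail**

Step 9. Face selection at C10 may be insufficient, with cycloaddition on the diene face that carries the C19 methyl group competing, and slow bond formation at the tetrasubstituted terminus may let the allenoate oligomerise. The fallback makes the cycloaddition intramolecular by tying the dienophile to C18. It sets out from amide 15, which is N-acylated with buta-2,3-dienoyl chloride (LiN(SiMe3)2, THF, −78 °C) to the acyclic imide (1S)-N-(buta-2,3-dienoyl)-2-ethenyl-1,3-dimethylcyclohex-2-ene-1-carboxamide F1. Heating F1 in toluene (type 2 intramolecular Diels–Alder reaction) can bring the three-atom C(=O)–NH–C(=O) bridge over C10 only from the C18 face. It forms the same C9–C10 and C7–C8 bonds and gives the bridged cyclic imide (4S,9S,10S)-11,18-dioxo-11,18-epimino-12,13,14,15,16-pentanorlabda-5,8(17)-diene F2. Ethanolysis (EtOH, Et3N, DMAP cat., 50 °C) at the less hindered C11 carbonyl opens it to ethyl (4S,9S,10S)-18-amino-18-oxo-12,13,14,15,16-pentanorlabda-5,8(17)-dien-11-oate F3. Dehydration as in step 8 ((CF3CO)2O, pyridine) comes back to the route at 18, now as the single C9 epimer with the ester on the C18 face, which step 10 converts into 20.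

Step 11. Hydrogen-atom transfer may not discriminate cleanly between the two alkenes, the doubly allylic C7 methylene may autoxidise under cobalt and O2, or O2 trapping at C8 may show low face selectivity. The fallback replaces the radical hydration by ionic Markovnikov hydration. It sets out from 20: Hg(OAc)2 in THF/H2O should add only to the exocyclic alkene, water opening the mercurinium ion at C8 anti to the syn-axial C20 methyl, to give ethyl (4S,8S,9S,10S)-17-(acetoxymercurio)-8-hydroxy-18-nitrilo-12,13,14,15,16-pentanorlabd-5-en-11-oate F4. Demercuration with NaBH4 in aq. NaOH at 0 °C returns to the route at 21.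

Step 17. Oxidative addition to the alkenyl chloride may be slow, and the volatile chloroprene may polymerise or evaporate before it couples, leaving the alkylborane to decompose. The fallback changes the C12–C13 bond formation from palladium cross-coupling to copper-catalysed alkylation of a Grignard reagent. It sets out from 27, which is hydroborated as before to 29 and then oxidised (30% H2O2, aq. NaOAc) to (4S,5S,6R,8S,9S,10R)-12-hydroxy-6,8-bis(triethylsilyloxy)-13,14,15,16-tetranorlabdane-18-nitrile F5. I2, PPh3 and imidazole convert it into (4S,5S,6R,8S,9S,10R)-12-iodo-6,8-bis(triethylsilyloxy)-13,14,15,16-tetranorlabdane-18-nitrile F6. Buta-1,3-dien-2-ylmagnesium chloride (from 28 and Mg in THF) with Li2CuCl4 (cat.) at −20 → 0 °C then comes back to the route at 30; the hindered tertiary nitrile should not be attacked at this temperature.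

**Further compounds**

F1 | step 9 | (1S)-N-(buta-2,3-dienoyl)-2-ethenyl-1,3-dimethylcyclohex-2-ene-1-carboxamide | C=C=CC(=O)NC(=O)[C@@]1(C)CCCC(C)=C1C=C
F2 | step 9 | (4S,9S,10S)-11,18-dioxo-11,18-epimino-12,13,14,15,16-pentanorlabda-5,8(17)-diene (bridged cyclic imide) | O=C1NC(=O)[C@@]2(C)CCC[C@@]3(C)[C@@H]1C(=C)CC=C23
F3 | step 9 | ethyl (4S,9S,10S)-18-amino-18-oxo-12,13,14,15,16-pentanorlabda-5,8(17)-dien-11-oate | CCOC(=O)[C@@H]1[C@]2(C)CCC[C@](C)(C(N)=O)C2=CCC1=C
F4 | step 11 | ethyl (4S,8S,9S,10S)-17-(acetoxymercurio)-8-hydroxy-18-nitrilo-12,13,14,15,16-pentanorlabd-5-en-11-oate | CCOC(=O)[C@H]1[C@]2(C)CCC[C@](C)(C#N)C2=CC[C@]1(C[Hg]OC(C)=O)O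
F5 | step 17 | (4S,5S,6R,8S,9S,10R)-12-hydroxy-6,8-bis(triethylsilyloxy)-13,14,15,16-tetranorlabdane-18-nitrile | OCC[C@H]1[C@]2(C)CCC[C@](C)(C#N)[C@H]2[C@H](O[Si](CC)(CC)CC)C[C@]1(C)O[Si](CC)(CC)CC
F6 | step 17 | (4S,5S,6R,8S,9S,10R)-12-iodo-6,8-bis(triethylsilyloxy)-13,14,15,16-tetranorlabdane-18-nitrile | ICC[C@H]1[C@]2(C)CCC[C@](C)(C#N)[C@H]2[C@H](O[Si](CC)(CC)CC)C[C@]1(C)O[Si](CC)(CC)CC
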